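**Retrosynthetic overview**
1. Target 17 ⇒ hydrogenolysis of eight benzyl ethers ⇒ two aryl ester bonds (at O7 and O3') made from 5,4'-di-O-benzylcatechin 13 and galloyl chloride 15. O7 and O3' are marked as MOM ethers, and O5 and O4' as benzyl ethers, already on the monocyclic building blocks.
2. C3–OH ⇒ hydroboration–oxidation of the C3=C4 bond of (2S)-flav-3-ene 10, anti to ring B, so that C2 relays its configuration to C3.
3. Ring C (O1–C2 bond) ⇒ enantioconvergent, chiral-acid-catalysed cyclodehydration of the racemic open-chain allylic alcohol 8. Alcohol 8 comes from enone 7, the Claisen–Schmidt union of aldehyde 3 (ring A + C4) and ketone 6 (ring B + C2, C3).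
4. Enabling feature: the C2–C3–C4 chain lies between ring B (O4' para to C2) and ring A (O5, O7 and the C8a oxygen ortho/para to C4a). At the flavene oxidation level it ionises to one achiral, delocalised 1,3-diarylallyl cation. This erases carbinol configuration, allylic regiochemistry and alkene geometry, and the C8a–OH can reach only C2.
5. Ring order: rings A, B and both galloyl rings are bought as arenes. Ring C is the only ring made and is closed last.

Key step: step 7

Assumption: the sense of induction of the BINOL-derived catalyst cannot be derived with certainty from the analogies. The hand of the catalyst is chosen so that (2S)-10 is formed.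

Step 1
Reactants: 1 2,4,6-trihydroxybenzaldehyde
Product: 2 2,6-dihydroxy-4-(methoxymethoxy)benzaldehyde
Conditions: MOMCl (1.0 equiv), K2CO3 (1.0 equiv), acetone, 0 °C → rt
Reagents that add atoms: chloromethyl methyl ether, COCCl
Why: Williamson-type O-alkylation; the 4-OH, para to the formyl group, is the most acidic hydroxyl and the only one not hydrogen-bonded to C=O, so one equivalent of base and MOMCl should mark the later O7 selectively.

Step 2
Reactants: 2 2,6-dihydroxy-4-(methoxymethoxy)benzaldehyde
Product: 3 2-(benzyloxy)-6-hydroxy-4-(methoxymethoxy)benzaldehyde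
Conditions: BnBr (1.05 equiv), K2CO3 (1.1 equiv), DMF, rt
Reagents that add atoms: benzyl bromide, BrCc1ccccc1
Why: Williamson etherification of one of two equivalent chelated hydroxyls; after the first benzylation the remaining OH is held more strongly by the aldehyde, so the reaction should stop at the mono-ether and leave the later O1 free.

Step 3
Reactants: 4 3',4'-dihydroxyacetophenone
Product: 5 4'-(benzyloxy)-3'-hydroxyacetophenone
Conditions: BnBr (1.0 equiv), K2CO3 (1.0 equiv), acetone, rt → 40 °C
Reagents that add atoms: benzyl bromide, BrCc1ccccc1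
Why: Regioselective Williamson etherification; the 4'-OH is para to the acetyl group and more acidic, so with one equivalent of base its phenoxide is benzylated in preference to the 3'-OH.

Step 4
Reactants: 5 4'-(benzyloxy)-3'-hydroxyacetophenone
Product: 6 4'-(benzyloxy)-3'-(methoxymethoxy)acetophenone
Conditions: MOMCl (1.3 equiv), K2CO3, acetone, rt
Reagents that add atoms: chloromethyl methyl ether, COCCl
Why: Williamson-type MOM protection of the only remaining phenol marks the later O3' with the same acid-labile group as O7.

Step 5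
Reactants: 3 2-(benzyloxy)-6-hydroxy-4-(methoxymethoxy)benzaldehyde; 6 4'-(benzyloxy)-3'-(methoxymethoxy)acetophenone
Product: 7 (E)-3-[2-(benzyloxy)-6-hydroxy-4-(methoxymethoxy)phenyl]-1-[4-(benzyloxy)-3-(methoxymethoxy)phenyl]prop-2-en-1-one
Conditions: KOH (50 % aq), EtOH, rt → 45 °C, dark; then AcOH to pH 6
Reagents that add atoms: none
Why: Claisen–Schmidt condensation (aldol addition, then E1cB loss of water) as used for 2-hydroxychalcones; the thermodynamically favoured E-enone forms, and MOM and benzyl ethers are inert to hydroxide.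

Step 6
Reactants: 7 the (E)-enone of step 5
Product: 8 rac-(E)-3-[2-(benzyloxy)-6-hydroxy-4-(methoxymethoxy)phenyl]-1-[4-(benzyloxy)-3-(methoxymethoxy)phenyl]prop-2-en-1-ol
Conditions: DIBAL-H (2.5 equiv), CH2Cl2, −78 °C; aq Rochelle salt; short plug of Et3N-deactivated silica
Reagents that add atoms: none
Why: 1,2-Reduction of an aryl enone with DIBAL-H (the first equivalent only turns the phenol into its aluminium phenoxide); the carbinol centre is made racemic on purpose because step 7 erases it, and the aprotic conditions and non-acidic work-up should keep the ionisable alcohol intact.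

Step 7
Reactants: 8 the racemic (E)-allylic alcohol of step 6
Product: 10 (2S)-5-(benzyloxy)-2-[4-(benzyloxy)-3-(methoxymethoxy)phenyl]-7-(methoxymethoxy)-2H-chromene, via diarylallyl cation 9 (not isolated)
Conditions: 3,3'-bis(2,4,6-triisopropylphenyl)-BINOL N-triflylphosphoramide (5 mol %, the enantiomer that gives the drawn configuration), 4 Å MS, toluene (0.01 M), −78 °C, Ar, dark; Et3N quench at −78 °C
Reagents that add atoms: none
Why: The strong chiral acid protonates the allylic hydroxyl of either enantiomer of 8 (and of any 1,3-transposed or Z isomer that forms on handling), water leaves into the sieves, and all of them give the same achiral 1,3-diarylallyl cation 9, whose charge is shared by C2, C4, the 4'-benzyloxy ring B and the 5,7,8a-trioxygenated ring A, so that the C3–C4 bond has enough single-bond character to rotate into the cisoid geometry needed for closure. The closest known reaction type is the asymmetric intramolecular allylic substitution of (E)-2-(3-hydroxyalk-1-enyl)phenols to 2H-chromenes catalysed by BINOL N-triflylphosphoramides through contact ion pairs, with the Pd-catalysed enantioselective cyclisation of the corresponding allylic acetates to 2-aryl-2H-chromenes as a second analogy. Ring C closes by O1–C2 bond formation in a 6-endo-trig capture of the allyl cation by the C8a hydroxyl, which can equally be read as a disrotatory oxa-6π closure of the O-protonated vinylogous ortho-quinone methide. The only new stereocentre, C2, is controlled by the catalyst: the phosphoramidate anion stays hydrogen-bonded to the C8a–OH that it deprotonates and ion-paired to 9, so its 3,3'-aryl walls leave one face of C2 open, and since both enantiomers of 8 pass through 9 the step is enantioconvergent. The step needs O- over C-alkylation and ring closure over oligomerisation, which the substrate secures by having a single free hydroxyl placed next to the side chain (attack at C4 would give a four-membered ring) and which high dilution supports, and it needs catalysed over uncatalysed ionisation, which toluene at −78 °C secures because neutral 8 should not ionise there. The amine quench at low temperature stops re-ionisation of the C2–O1 bond of 10, which is carried on at once.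

Step 8
Reactants: 10 the (2S)-flav-3-ene of step 7
Product: 12 (2R,3S)-5-(benzyloxy)-2-[4-(benzyloxy)-3-(methoxymethoxy)phenyl]-7-(methoxymethoxy)chroman-3-ol, via flavan-3-ylborane 11 (not isolated)
Conditions: BH3·THF (2 equiv), THF, 0 °C → rt; then 3 M NaOH, 30 % H2O2, 0 °C
Reagents that add atoms: borane–THF, B.C1CCOC1 (boron stays only in 11); hydrogen peroxide, OO
Why: Hydroboration–oxidation of a flav-3-ene; boron goes to C3 because electron-rich ring A stabilises positive charge at C4, syn addition occurs on the face opposite to the C2 aryl group, and the C–B bond is oxidised with retention, so C3 is set 2,3-trans (3S) by substrate control from C2, whose descriptor changes from S to R only through the CIP ranking.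

Step 9
Reactants: 12 the bis-MOM flavan-3-ol of step 8
Product: 13 (2R,3S)-5-(benzyloxy)-2-[4-(benzyloxy)-3-hydroxyphenyl]chroman-3,7-diol (5,4'-di-O-benzyl-(+)-catechin)
Conditions: conc HCl (cat), MeOH–THF, 40 °C
Reagents that add atoms: none
Why: Acid-catalysed acetal exchange (methanolysis) removes both aryl MOM ethers as dimethoxymethane, the excess methanol traps the methoxymethyl cation before it can attack ring A, and the benzyl ethers, the secondary alcohol and both stereocentres should be untouched under these mild conditions.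

Step 10
Reactants: 14 3,4,5-tris(benzyloxy)benzoic acid
Product: 15 3,4,5-tris(benzyloxy)benzoyl chloride
Conditions: (COCl)2 (1.3 equiv), DMF (cat), CH2Cl2, 0 °C → rt
Reagents that add atoms: oxalyl chloride, O=C(Cl)C(=O)Cl
Why: Standard acid chloride formation through the Vilsmeier-type chloroiminium catalyst; benzyl ethers are inert.

Step 11
Reactants: 13 5,4'-di-O-benzyl-(+)-catechin; 15 3,4,5-tris(benzyloxy)benzoyl chloride (2.1 equiv)
Product: 16 5,4'-di-O-benzyl-(+)-catechin 7,3'-bis[3,4,5-tris(benzyloxy)benzoate]
Conditions: K2CO3 (2.5 equiv), acetone, 0 °C → rt, no DMAP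
Reagents that add atoms: none
Why: Phenoxide-selective O-acylation; carbonate deprotonates only the 7-OH and 3'-OH, whose phenoxides react with the aroyl chloride far faster than the neutral secondary 3-OH in the absence of a nucleophilic catalyst, and C2 is safe because O4' is still benzylated and no quinone methide can form.

Step 12
Reactants: 16 the octabenzyl bis-gallate of step 11
Product: 17 catechin 7,3'-di-O-gallate, (2R,3S)
Conditions: H2 (1 atm), 20 % Pd(OH)2/C, THF–EtOAc, rt; filtration, evaporation
Reagents that add atoms: none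
Why: Catalytic hydrogenolysis cleaves all eight benzyl ethers under neutral conditions that leave the two aryl esters, the cyclic C2–O1 ether and both stereocentres intact, and no base is present that could move the 3'-galloyl group to O4'.

**Compound list**
1 | 2,4,6-trihydroxybenzaldehyde | O=Cc1c(O)cc(O)cc1O | starting material
2 | 2,6-dihydroxy-4-(methoxymethoxy)benzaldehyde | O=Cc1c(O)cc(OCOC)cc1O | intermediate
3 | 2-(benzyloxy)-6-hydroxy-4-(methoxymethoxy)benzaldehyde | O=Cc1c(O)cc(OCOC)cc1OCc1ccccc1 | intermediate
4 | 3',4'-dihydroxyacetophenone | CC(=O)c1ccc(O)c(O)c1 | starting material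
5 | 4'-(benzyloxy)-3'-hydroxyacetophenone | CC(=O)c1ccc(OCc2ccccc2)c(O)c1 | intermediate
6 | 4'-(benzyloxy)-3'-(methoxymethoxy)acetophenone | CC(=O)c1ccc(OCc2ccccc2)c(OCOC)c1 | intermediate
7 | (E)-3-[2-(benzyloxy)-6-hydroxy-4-(methoxymethoxy)phenyl]-1-[4-(benzyloxy)-3-(methoxymethoxy)phenyl]prop-2-en-1-one | COCOc1cc(O)c(/C=C/C(=O)c2ccc(OCc3ccccc3)c(OCOC)c2)c(OCc2ccccc2)c1 | intermediate
8 | rac-(E)-3-[2-(benzyloxy)-6-hydroxy-4-(methoxymethoxy)phenyl]-1-[4-(benzyloxy)-3-(methoxymethoxy)phenyl]prop-2-en-1-ol | COCOc1cc(O)c(/C=C/C(O)c2ccc(OCc3ccccc3)c(OCOC)c2)c(OCc2ccccc2)c1 | intermediate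
9 | 1,3-diarylallyl cation (ion pair with the chiral phosphoramidate; one resonance form drawn) | COCOc1cc(O)c(C=C[CH+]c2ccc(OCc3ccccc3)c(OCOC)c2)c(OCc2ccccc2)c1 | intermediate (not isolated)
10 | (2S)-5-(benzyloxy)-2-[4-(benzyloxy)-3-(methoxymethoxy)phenyl]-7-(methoxymethoxy)-2H-chromene | COCOc1cc(OCc3ccccc3)c2c(c1)O[C@H](c1ccc(OCc3ccccc3)c(OCOC)c1)C=C2 | intermediate
11 | 2,3-trans-flavan-3-ylborane (boron at C3, opposite to ring B; drawn as the monoalkylborane) | COCOc1cc(OCc3ccccc3)c2c(c1)O[C@H](c1ccc(OCc3ccccc3)c(OCOC)c1)[C@@H](B)C2 | intermediate (not isolated)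
12 | (2R,3S)-5-(benzyloxy)-2-[4-(benzyloxy)-3-(methoxymethoxy)phenyl]-7-(methoxymethoxy)chroman-3-ol | COCOc1cc(OCc3ccccc3)c2c(c1)O[C@H](c1ccc(OCc3ccccc3)c(OCOC)c1)[C@@H](O)C2 | intermediate
13 | (2R,3S)-5-(benzyloxy)-2-[4-(benzyloxy)-3-hydroxyphenyl]chroman-3,7-diol | Oc1cc(OCc3ccccc3)c2c(c1)O[C@H](c1ccc(OCc3ccccc3)c(O)c1)[C@@H](O)C2 | intermediate
14 | 3,4,5-tris(benzyloxy)benzoic acid | O=C(O)c1cc(OCc2ccccc2)c(OCc2ccccc2)c(OCc2ccccc2)c1 | starting material
15 | 3,4,5-tris(benzyloxy)benzoyl chloride | O=C(Cl)c1cc(OCc2ccccc2)c(OCc2ccccc2)c(OCc2ccccc2)c1 | intermediate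
16 | 5,4'-di-O-benzyl-(+)-catechin 7,3'-bis[3,4,5-tris(benzyloxy)benzoate] | O=C(Oc1cc(OCc4ccccc4)c2c(c1)O[C@H](c1ccc(OCc4ccccc4)c(OC(=O)c3cc(OCc4ccccc4)c(OCc4ccccc4)c(OCc4ccccc4)c3)c1)[C@@H](O)C2)c1cc(OCc2ccccc2)c(OCc2ccccc2)c(OCc2ccccc2)c1 | intermediate
17 | catechin 7,3'-di-O-gallate, (2R,3S) | O=C(Oc1cc(O)c2c(c1)O[C@H](c1ccc(O)c(OC(=O)c3cc(O)c(O)c(O)c3)c1)[C@@H](O)C2)c1cc(O)c(O)c(O)c1 | target

**Step count**
Total steps: 12. Longest linear sequence: 9 (steps 1, 2, 5, 6, 7, 8, 9, 11, 12).

**Steps most likely to fail**

Step 7. Enantiocontrol may be lost through uncatalysed ionisation of the very electron-rich alcohol or through re-ionisation of the product. The cation may also be consumed by intermolecular Friedel–Crafts oligomerisation.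
The fallback gives up asymmetric ring closure and resolves afterwards. It sets out from 8 and comes back at 12.
- Alcohol 8 would be cyclised with an achiral acid (PPTS, CH2Cl2, 0 °C) to the racemic flav-3-ene F1.
- This would be hydroborated and oxidised as in step 8 to the racemic 2,3-trans-flavan-3-ol F2.
- The racemate would be resolved by lipase-catalysed acyl transfer (Burkholderia cepacia lipase, vinyl acetate, MTBE, 35 °C).
- By the empirical size rule for lipases, the (3R)-enantiomer should be converted into the (2S,3R)-3-acetate F3. The alcohol left unreacted is 12.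

Step 6. The allylic alcohol may ionise during work-up or on silica and close the ring spontaneously without stereocontrol. Conjugate reduction may also compete.
The fallback never liberates the free hydroxy-phenol and changes the activation mode from acid to transition metal. It sets out from 7 and comes back at 10.
- The aluminium alkoxide/phenoxide from the DIBAL-H reduction would be trapped at −78 °C with Ac2O, pyridine and DMAP. This gives the storable racemic diacetate F4, whose masked phenol cannot cyclise.
- The diacetate would then undergo Pd-catalysed asymmetric intramolecular allylic etherification (Pd2(dba)3·CHCl3, TADDOL-derived phosphoramidite, K2CO3, MeOH–THF, 0 °C).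
- In that reaction the aryl acetate is methanolysed in situ, the allylic acetate ionises to a π-allylpalladium complex, and the phenoxide closes 6-endo-trig to 10.

Step 11. The secondary 3-OH may be acylated as well, or the hindered 3'-OH may be acylated incompletely, giving inseparable ester mixtures.
The fallback replaces chemoselectivity by protection. It sets out from 12 and comes back at 17.
- Compound 12 would be benzylated (NaH, BnBr, DMF, 0 °C) to the 3-O-benzyl ether F5.
- The MOM groups would be removed as in step 9 to give the bis-phenol F6.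
- Both phenols would be acylated under forcing conditions (15, K2CO3, DMAP cat, acetone) to the nonabenzyl bis-gallate F7.
- Hydrogenolysis as in step 12 would cleave nine benzyl ethers to 17.

**Further compounds**
F1 | step 7 | rac-5-(benzyloxy)-2-[4-(benzyloxy)-3-(methoxymethoxy)phenyl]-7-(methoxymethoxy)-2H-chromene | COCOc1cc(OCc3ccccc3)c2c(c1)OC(c1ccc(OCc3ccccc3)c(OCOC)c1)C=C2
F2 | step 7 | rac-2,3-trans-5-(benzyloxy)-2-[4-(benzyloxy)-3-(methoxymethoxy)phenyl]-7-(methoxymethoxy)chroman-3-ol (both enantiomers) | COCOc1cc(OCc3ccccc3)c2c(c1)O[C@H](c1ccc(OCc3ccccc3)c(OCOC)c1)[C@@H](O)C2.COCOc1cc(OCc3ccccc3)c2c(c1)O[C@@H](c1ccc(OCc3ccccc3)c(OCOC)c1)[C@H](O)C2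
F3 | step 7 | (2S,3R)-5-(benzyloxy)-2-[4-(benzyloxy)-3-(methoxymethoxy)phenyl]-7-(methoxymethoxy)chroman-3-yl acetate | COCOc1cc(OCc3ccccc3)c2c(c1)O[C@@H](c1ccc(OCc3ccccc3)c(OCOC)c1)[C@H](OC(C)=O)C2
F4 | step 6 | rac-(E)-3-[2-acetoxy-6-(benzyloxy)-4-(methoxymethoxy)phenyl]-1-[4-(benzyloxy)-3-(methoxymethoxy)phenyl]prop-2-enyl acetate | COCOc1cc(OC(C)=O)c(/C=C/C(OC(C)=O)c2ccc(OCc3ccccc3)c(OCOC)c2)c(OCc2ccccc2)c1
F5 | step 11 | (2R,3S)-3,5-bis(benzyloxy)-2-[4-(benzyloxy)-3-(methoxymethoxy)phenyl]-7-(methoxymethoxy)chroman | COCOc1cc(OCc3ccccc3)c2c(c1)O[C@H](c1ccc(OCc3ccccc3)c(OCOC)c1)[C@@H](OCc1ccccc1)C2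
F6 | step 11 | (2R,3S)-3,5-bis(benzyloxy)-2-[4-(benzyloxy)-3-hydroxyphenyl]chroman-7-ol | Oc1cc(OCc3ccccc3)c2c(c1)O[C@H](c1ccc(OCc3ccccc3)c(O)c1)[C@@H](OCc1ccccc1)C2
F7 | step 11 | 3,5,4'-tri-O-benzyl-(+)-catechin 7,3'-bis[3,4,5-tris(benzyloxy)benzoate] | O=C(Oc1cc(OCc4ccccc4)c2c(c1)O[C@H](c1ccc(OCc4ccccc4)c(OC(=O)c3cc(OCc4ccccc4)c(OCc4ccccc4)c(OCc4ccccc4)c3)c1)[C@@H](OCc1ccccc1)C2)c1cc(OCc2ccccc2)c(OCc2ccccc2)c(OCc2ccccc2)c1
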